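**Plan**

- Retrosynthesis: the acetate goes back to the C8 alcohol, the cyclopropane to a cis C4=C5 alkene, and the alcohol to a ketone (cycloocta[c]furan numbering: C1 lactone C=O, O2, C3 OCH2, C3a=C9a butenolide alkene, C4–C9 carbocycle; the cyclopropane CH2 bridges C4 and C5).
- The ring bonds C6–C7 and C3a–C4 are then cut together; this releases C4–C5–C6 with its methyl group as crotonaldehyde and leaves the open-chain β-keto ester / alkenyl triflate 10.
- Enabling feature: C7 is α to the C8 oxygen (with a removable ester it is a soft carbon acid), C6 and C4 are the β-carbon and carbonyl carbon of an enal, and C3a is the β-carbon of the butenolide, which can carry a triflate and become an alkenylchromium.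
- Forward order: side chain → nitroalkene → butenolide ring attached at C9 → triflate and β-keto ester arm → eight-membered ring by a one-flask Michael / Nozaki–Hiyama–Kishi (5+3) annulation → diene → ketone → alcohol → cyclopropane → acetate.
- Stereochemistry: side-chain methyl from (R)-citronellyl bromide; C9 by thiourea-catalysed nitro-Michael addition; C6 by iminium catalysis; C8 by oxazaborolidine reduction; C4/C5 by hydroxyl-directed cyclopropanation.

Key step: step 7

Remark: 8 and 12 are written as free aldehydes; 12 may rest in the flask as its cyclic hemiacetal, which does not change the chemistry.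

**Route**

Step 1
Reactants: 1 (R)-citronellyl bromide [(6R)-8-bromo-2,6-dimethyloct-2-ene]
Product: 2 (6R)-2,6-dimethyl-8-nitrooct-2-ene
Conditions: AgNO2, Et2O, 0 °C to rt, dark
Reagents that add atoms: silver nitrite, [Ag+].[O-]N=O
Why: Victor Meyer–Kornblum substitution, in which the primary bromide should be displaced by nitrite through nitrogen with silver assistance, the chiral-pool methyl stereocenter being untouched.

Step 2
Reactants: 2 (6R)-2,6-dimethyl-8-nitrooct-2-ene
Product: 4 (6R,7E)-2,6-dimethyl-8-nitroocta-2,7-diene, via selenide 3 (not isolated)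
Conditions: n-BuLi, THF, −78 °C; PhSeBr, −78 °C; then 30% H2O2, pyridine, CH2Cl2, 0 °C to rt
Reagents that add atoms: none
Why: α-Selenenylation of the lithium nitronate followed by selenoxide syn-elimination toward the only β-hydrogens should give the conjugated (E)-nitroalkene, with no strong base present once the alkene next to the stereocenter exists.

Step 3
Reactants: 4 (6R,7E)-2,6-dimethyl-8-nitroocta-2,7-diene; 5 tetronic acid [4-hydroxyfuran-2(5H)-one]
Product: 6 3-[(2S,3R)-3,7-dimethyl-1-nitrooct-6-en-2-yl]-4-hydroxyfuran-2(5H)-one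
Conditions: trans-1-[3,5-bis(trifluoromethyl)phenyl]-3-[2-(dimethylamino)cyclohexyl]thiourea (10 mol %) of the enantiomeric series that gives the 2S product, THF, 0 °C
Reagents that add atoms: none
Why: Bifunctional thiourea–amine catalysed Michael addition of a cyclic 1,3-dicarbonyl compound to a nitroalkene, in which C3 of tetronic acid should add to the β-carbon and the catalyst enantiomer fixes the new stereocenter (the later C9) as 2S.

Step 4
Reactants: 6 3-[(2S,3R)-3,7-dimethyl-1-nitrooct-6-en-2-yl]-4-hydroxyfuran-2(5H)-one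
Product: 7 4-[(2S,3R)-3,7-dimethyl-1-nitrooct-6-en-2-yl]-5-oxo-2,5-dihydrofuran-3-yl trifluoromethanesulfonate
Conditions: Tf2O, iPr2NEt (1.1 equiv), CH2Cl2, −78 °C
Reagents that add atoms: trifluoromethanesulfonic anhydride, O=S(=O)(OS(=O)(=O)C(F)(F)F)C(F)(F)F
Why: O-Sulfonylation of the vinylogous acid, which is far more acidic than the nitroalkane, should give the alkenyl triflate that later becomes the alkenyl nucleophile at C3a.

Step 5
Reactants: 7 4-[(2S,3R)-3,7-dimethyl-1-nitrooct-6-en-2-yl]-5-oxo-2,5-dihydrofuran-3-yl trifluoromethanesulfonate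
Product: 8 4-[(2S,3R)-3,7-dimethyl-1-oxooct-6-en-2-yl]-5-oxo-2,5-dihydrofuran-3-yl trifluoromethanesulfonate
Conditions: aq. TiCl3, NH4OAc, THF/H2O, 0 °C to rt
Reagents that add atoms: water, O
Why: Reductive Nef reaction, in which trivalent titanium reduces the primary nitro group to the imine that hydrolyses to the aldehyde under buffered, base-free conditions meant to spare the triflate and the epimerisable α-stereocenter.

Step 6
Reactants: 8 4-[(2S,3R)-3,7-dimethyl-1-oxooct-6-en-2-yl]-5-oxo-2,5-dihydrofuran-3-yl trifluoromethanesulfonate; 9 ethyl diazoacetate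
Product: 10 ethyl (4S,5R)-5,9-dimethyl-3-oxo-4-[2-oxo-4-(trifluoromethanesulfonyloxy)-2,5-dihydrofuran-3-yl]dec-8-enoate
Conditions: SnCl2 (10 mol %), CH2Cl2, rt
Reagents that add atoms: none
Why: Roskamp homologation (Lewis-acid-promoted addition of the diazo ester to the aldehyde, 1,2-hydride shift, loss of N2) should give the β-keto ester that activates C7, without base, so that the α-stereocenter is kept.

Step 7
Reactants: 10 ethyl (4S,5R)-5,9-dimethyl-3-oxo-4-[2-oxo-4-(trifluoromethanesulfonyloxy)-2,5-dihydrofuran-3-yl]dec-8-enoate; 11 (E)-crotonaldehyde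
Product: 13 ethyl (6S,9S)-4-hydroxy-6-methyl-9-[(2R)-6-methylhept-5-en-2-yl]-1,8-dioxo-1,3,4,5,6,7,8,9-octahydrocycloocta[c]furan-7-carboxylate (epimers at C4 and C7), via keto aldehyde 12 (not isolated)
Conditions: 11 (1.05 equiv), (R)-α,α-diphenylprolinol trimethylsilyl ether (10 mol %), PhCO2H (10 mol %), toluene, 0 °C; then dilution with degassed DMF/THF (2 mM), CrCl2 (8 equiv), NiCl2 (10 mol %), rt
Reagents that add atoms: none
Why: Stage one is an iminium-catalysed Michael addition: the prolinol ether and 11 form an (E)-iminium ion, and the enol of the β-keto ester of 10 adds through C7 to its β-carbon from the face not covered by the diphenyl(silyloxy)methyl group, which forms C6–C7 and sets the C6 methyl stereocenter by catalyst control (hydrolysis then frees aldehyde 12). Stage two is an intramolecular Nozaki–Hiyama–Kishi reaction: zerovalent nickel inserts into the alkenyl C–OTf bond at C3a, the alkenyl group passes to chromium, and the alkenylchromium adds to the tethered aldehyde carbon C4, which forms C3a–C4. This closes the eight-membered ring by an 8-exo-trig addition to the carbonyl group, eased by three trigonal ring atoms (C3a and C9a held cis by the butenolide, and C8). The closest known reaction types are the diarylprolinol silyl ether catalysed Michael addition of β-keto esters to enals and chromium-mediated medium-ring closures of alkenyl triflates onto aldehydes; joining them in one flask makes crotonaldehyde a three-carbon linchpin in a (5+3) annulation. The step needs C-alkylation at C7 only (the 1,3-dicarbonyl unit is the sole soft carbon acid), 1,4- instead of 1,2-attack on 11 (iminium activation) and attack of chromium on the aldehyde in the presence of ketone, ester and lactone (inherent to alkenylchromium reagents). The new centers at C4 and C7 need no control, because both are erased in steps 8 and 9.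

Step 8
Reactants: 13 ethyl (6S,9S)-4-hydroxy-6-methyl-9-[(2R)-6-methylhept-5-en-2-yl]-1,8-dioxo-1,3,4,5,6,7,8,9-octahydrocycloocta[c]furan-7-carboxylate
Product: 14 ethyl (4Z,6S,9S)-6-methyl-9-[(2R)-6-methylhept-5-en-2-yl]-1,8-dioxo-1,3,6,7,8,9-hexahydrocycloocta[c]furan-7-carboxylate (epimers at C7)
Conditions: Burgess reagent, toluene, 60 °C
Reagents that add atoms: none
Why: Burgess dehydration (syn-elimination of the sulfamate ester) should give the C4=C5 alkene from either C4 epimer, since C5 carries the only β-hydrogens, and the alkene is necessarily cis in the eight-membered ring.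

Step 9
Reactants: 14 ethyl (4Z,6S,9S)-6-methyl-9-[(2R)-6-methylhept-5-en-2-yl]-1,8-dioxo-1,3,6,7,8,9-hexahydrocycloocta[c]furan-7-carboxylate
Product: 15 (4Z,6R,9S)-6-methyl-9-[(2R)-6-methylhept-5-en-2-yl]-6,7-dihydrocycloocta[c]furan-1,8(3H,9H)-dione
Conditions: LiCl, H2O, DMSO, 120 °C
Reagents that add atoms: none
Why: Krapcho dealkoxycarbonylation (chloride attacks the ethyl group, CO2 is lost) removes the ester that activated C7 and returns C7 as CH2 under essentially neutral conditions.

Step 10
Reactants: 15 (4Z,6R,9S)-6-methyl-9-[(2R)-6-methylhept-5-en-2-yl]-6,7-dihydrocycloocta[c]furan-1,8(3H,9H)-dione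
Product: 16 (4Z,6R,8R,9S)-8-hydroxy-6-methyl-9-[(2R)-6-methylhept-5-en-2-yl]-6,7,8,9-tetrahydrocycloocta[c]furan-1(3H)-one
Conditions: (S)-2-methyl-CBS-oxazaborolidine (20 mol %), catecholborane, toluene, −78 °C
Reagents that add atoms: none
Why: Corey–Bakshi–Shibata reduction, in which the oxazaborolidine tells the branched C9 side (large) from the C7 methylene side (small) and should deliver hydride to give the 8R alcohol cis to the C9 side chain, while lactone and alkenes are inert to catecholborane at this temperature.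

Step 11
Reactants: 16 (4Z,6R,8R,9S)-8-hydroxy-6-methyl-9-[(2R)-6-methylhept-5-en-2-yl]-6,7,8,9-tetrahydrocycloocta[c]furan-1(3H)-one
Product: 17 (4S,5S,6R,8R,9S)-8-hydroxy-6-methyl-9-[(2R)-6-methylhept-5-en-2-yl]-4,5-methano-4,5,6,7,8,9-hexahydrocycloocta[c]furan-1(3H)-one (cis-fused cyclopropane, CH2 on the face of the C8 oxygen)
Conditions: Et2Zn, CH2I2, CH2Cl2, −10 °C to rt
Reagents that add atoms: diiodomethane, ICI
Why: Hydroxyl-directed Simmons–Smith cyclopropanation, in which the zinc alkoxide at C8 should deliver the carbenoid to the C4=C5 alkene on its own face, which is also the face opposite the C6 methyl group, so that C4 and C5 are set syn to the C8 oxygen.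

Step 12
Reactants: 17 (4S,5S,6R,8R,9S)-8-hydroxy-6-methyl-9-[(2R)-6-methylhept-5-en-2-yl]-4,5-methano-4,5,6,7,8,9-hexahydrocycloocta[c]furan-1(3H)-one
Product: 18 (4S,5S,6R,8R,9S)-8-acetoxy-6-methyl-9-[(2R)-6-methylhept-5-en-2-yl]-4,5-methano-4,5,6,7,8,9-hexahydrocycloocta[c]furan-1(3H)-one (target)
Conditions: Ac2O, pyridine, DMAP (cat.), CH2Cl2, rt
Reagents that add atoms: acetic anhydride, CC(=O)OC(C)=O
Why: Acylation of the secondary alcohol proceeds with retention at C8 and should give the target acetate.

**Compound list**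

1 | (R)-citronellyl bromide, (6R)-8-bromo-2,6-dimethyloct-2-ene | BrCC[C@H](C)CCC=C(C)C | starting material
2 | (6R)-2,6-dimethyl-8-nitrooct-2-ene | [O-][N+](=O)CC[C@H](C)CCC=C(C)C | intermediate
3 | (6R)-2,6-dimethyl-8-nitro-8-(phenylselanyl)oct-2-ene (C8 epimers) | [O-][N+](=O)C([Se]c1ccccc1)C[C@H](C)CCC=C(C)C | intermediate
4 | (6R,7E)-2,6-dimethyl-8-nitroocta-2,7-diene | [O-][N+](=O)/C=C/[C@H](C)CCC=C(C)C | intermediate
5 | tetronic acid, 4-hydroxyfuran-2(5H)-one | O=C1OCC(O)=C1 | starting material
6 | 3-[(2S,3R)-3,7-dimethyl-1-nitrooct-6-en-2-yl]-4-hydroxyfuran-2(5H)-one | O=C1OCC(O)=C1[C@@H](C[N+](=O)[O-])[C@H](C)CCC=C(C)C | intermediate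
7 | 4-[(2S,3R)-3,7-dimethyl-1-nitrooct-6-en-2-yl]-5-oxo-2,5-dihydrofuran-3-yl trifluoromethanesulfonate | O=C1OCC(OS(=O)(=O)C(F)(F)F)=C1[C@@H](C[N+](=O)[O-])[C@H](C)CCC=C(C)C | intermediate
8 | 4-[(2S,3R)-3,7-dimethyl-1-oxooct-6-en-2-yl]-5-oxo-2,5-dihydrofuran-3-yl trifluoromethanesulfonate | O=C1OCC(OS(=O)(=O)C(F)(F)F)=C1[C@@H](C=O)[C@H](C)CCC=C(C)C | intermediate
9 | ethyl diazoacetate | CCOC(=O)C=[N+]=[N-] | starting material
10 | ethyl (4S,5R)-5,9-dimethyl-3-oxo-4-[2-oxo-4-(trifluoromethanesulfonyloxy)-2,5-dihydrofuran-3-yl]dec-8-enoate | O=C1OCC(OS(=O)(=O)C(F)(F)F)=C1[C@@H](C(=O)CC(=O)OCC)[C@H](C)CCC=C(C)C | intermediate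
11 | (E)-crotonaldehyde | C/C=C/C=O | starting material
12 | ethyl (3S)-2-{(2S,3R)-3,7-dimethyl-2-[2-oxo-4-(trifluoromethanesulfonyloxy)-2,5-dihydrofuran-3-yl]oct-6-enoyl}-3-methyl-5-oxopentanoate (C2 epimers) | O=C1OCC(OS(=O)(=O)C(F)(F)F)=C1[C@@H](C(=O)C(C(=O)OCC)[C@@H](C)CC=O)[C@H](C)CCC=C(C)C | intermediate
13 | ethyl (6S,9S)-4-hydroxy-6-methyl-9-[(2R)-6-methylhept-5-en-2-yl]-1,8-dioxo-1,3,4,5,6,7,8,9-octahydrocycloocta[c]furan-7-carboxylate (epimers at C4 and C7) | O=C1C(C(=O)OCC)[C@@H](C)CC(O)C2=C(C(=O)OC2)[C@@H]1[C@H](C)CCC=C(C)C | intermediate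
14 | ethyl (4Z,6S,9S)-6-methyl-9-[(2R)-6-methylhept-5-en-2-yl]-1,8-dioxo-1,3,6,7,8,9-hexahydrocycloocta[c]furan-7-carboxylate (C7 epimers) | O=C1C(C(=O)OCC)[C@@H](C)/C=C\C2=C(C(=O)OC2)[C@@H]1[C@H](C)CCC=C(C)C | intermediate
15 | (4Z,6R,9S)-6-methyl-9-[(2R)-6-methylhept-5-en-2-yl]-6,7-dihydrocycloocta[c]furan-1,8(3H,9H)-dione | O=C1C[C@@H](C)/C=C\C2=C(C(=O)OC2)[C@@H]1[C@H](C)CCC=C(C)C | intermediate
16 | (4Z,6R,8R,9S)-8-hydroxy-6-methyl-9-[(2R)-6-methylhept-5-en-2-yl]-6,7,8,9-tetrahydrocycloocta[c]furan-1(3H)-one | O[C@@H]1C[C@@H](C)/C=C\C2=C(C(=O)OC2)[C@@H]1[C@H](C)CCC=C(C)C | intermediate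
17 | (4S,5S,6R,8R,9S)-8-hydroxy-6-methyl-9-[(2R)-6-methylhept-5-en-2-yl]-4,5-methano-4,5,6,7,8,9-hexahydrocycloocta[c]furan-1(3H)-one | O[C@@H]1C[C@@H](C)[C@@H]2C[C@@H]2C2=C(C(=O)OC2)[C@@H]1[C@H](C)CCC=C(C)C | intermediate
18 | (4S,5S,6R,8R,9S)-8-acetoxy-6-methyl-9-[(2R)-6-methylhept-5-en-2-yl]-4,5-methano-4,5,6,7,8,9-hexahydrocycloocta[c]furan-1(3H)-one | CC(=O)O[C@@H]1C[C@@H](C)[C@@H]2C[C@@H]2C2=C(C(=O)OC2)[C@@H]1[C@H](C)CCC=C(C)C | target

**Count**

Total steps: 12. Longest linear sequence: 12 steps (from 1).

**Steps most likely to fail**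

Step 7. The secondary-amine catalyst may be consumed by addition–elimination at the triflate-bearing carbon, and the chromium-mediated closure of the eight-membered ring may lose out to protonolysis of the alkenylmetal or to intermolecular coupling. The fallback makes the same two bonds in the opposite order and forms the ring by ring expansion instead of direct closure. It sets out from 10: an intermolecular Nozaki–Hiyama–Kishi coupling with 11 (CrCl2, NiCl2 cat., DMF, with a chiral sulfonamide ligand on chromium to set the carbinol center) should give the dienyl carbinol ethyl (4S,5R)-4-{4-[(2E)-1-hydroxybut-2-en-1-yl]-2-oxo-2,5-dihydrofuran-3-yl}-5,9-dimethyl-3-oxodec-8-enoate F1. PPTS in toluene with molecular sieves should then close the δ-hydroxy β-keto ester to the ester-conjugated exocyclic enol ether, the alkylidene dihydropyran F2. Heating F2 in toluene at 140 °C should bring about the Claisen ring expansion of this 2-alkylidene-6-propenyl dihydropyran, which forms C6–C7, relays the carbinol configuration to C6 and gives 14 directly. The route is rejoined at 14; 12 and 13 are bypassed.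

Step 11. The zinc carbenoid may attack the electron-rich side-chain alkene faster than the C4=C5 alkene, which is deactivated by conjugation with the butenolide (loss of chemoselectivity), or the directing effect of the remote hydroxyl may be too weak for facial control. The fallback inverts the polarity of the cyclopropanation. It sets out from 16, which is treated with Me3S(O)I and NaH in DMSO (Corey–Chaykovsky conditions). The sulfoxonium ylide should add 1,6 to the dienyl lactone at C5 from the face opposite the C6 methyl group and close onto C4 with loss of DMSO, while isolated alkenes are inert to it. This gives 17 directly, where the route is rejoined (no new compound, entry F0).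

Step 5. The aqueous titanium reagent may hydrolyse or reduce the vinylogous acyl triflate, and the α-branched aldehyde may epimerise at the later C9 during the slow reduction of the free nitro compound. The fallback changes the order of events so that the sensitive triflate is made last. It sets out from 6: the nitronate is preformed with NaOMe in MeOH and reduced with buffered aq. TiCl3, which the free tetronic acid tolerates as its salt, to give the hydroxy aldehyde (2S,3R)-2-(4-hydroxy-2-oxo-2,5-dihydrofuran-3-yl)-3,7-dimethyloct-6-enal F3 (resting as its cyclic hemiacetal). Roskamp homologation with 9 (SnCl2 cat., CH2Cl2) should give the β-keto ester ethyl (4S,5R)-4-(4-hydroxy-2-oxo-2,5-dihydrofuran-3-yl)-5,9-dimethyl-3-oxodec-8-enoate F4. Selective O-sulfonylation of the far more acidic tetronic acid hydroxyl (Tf2O, one equivalent of iPr2NEt, −78 °C) then gives 10, where the route is rejoined; 7 and 8 are bypassed.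

Further compounds
F1 | step 7 | ethyl (4S,5R)-4-{4-[(2E)-1-hydroxybut-2-en-1-yl]-2-oxo-2,5-dihydrofuran-3-yl}-5,9-dimethyl-3-oxodec-8-enoate | O=C1OCC(C(O)/C=C/C)=C1[C@@H](C(=O)CC(=O)OCC)[C@H](C)CCC=C(C)C
F2 | step 7 | ethyl 2-[(7S)-7-[(2R)-6-methylhept-5-en-2-yl]-1-oxo-4-[(1E)-prop-1-en-1-yl]-1,3,4,7-tetrahydro-6H-furo[3,4-c]pyran-6-ylidene]acetate | CCOC(=O)C=C1OC(/C=C/C)C2=C(C(=O)OC2)[C@@H]1[C@H](C)CCC=C(C)C
F0 | step 11 | none | none
F3 | step 5 | (2S,3R)-2-(4-hydroxy-2-oxo-2,5-dihydrofuran-3-yl)-3,7-dimethyloct-6-enal | O=C1OCC(O)=C1[C@@H](C=O)[C@H](C)CCC=C(C)C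
F4 | step 5 | ethyl (4S,5R)-4-(4-hydroxy-2-oxo-2,5-dihydrofuran-3-yl)-5,9-dimethyl-3-oxodec-8-enoate | O=C1OCC(O)=C1[C@@H](C(=O)CC(=O)OCC)[C@H](C)CCC=C(C)C
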